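The route rests on cutting the C1–C11 bond of the target: the spiro ring-fusion carbon and the gem-dimethyl carbon of the cyclohexene, two fully substituted neighbours lying allylic to the C9=C10(Br) bromoalkene. That pattern is the retron of an ester-enolate Claisen shift. A six-membered lactone carrying a 1-bromo-2-methylpropenyl group on its O–CH carbon, a cis-diol unit and the complete side chain at its α-carbon is converted through its silyl ketene acetal into the cyclohexene β-hydroxy acid. One operation forges C1–C11, closes the carbocycle, keeps the vinyl bromide in place and sets the quaternary stereocentre by transfer from the lactone carbinol carbon. Spirolactonisation, reduction, oxetane-acetal closure and bromide inversion finish the tricycle.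

Key step: step 14

Remark: target locants follow 4,6-dioxatricyclo[5.4.0.0^1,5]undec-9-ene numbering (C1 spiro carbon, C5 acetal carbon, C7 C(Me)–O, C8 CHBr, C9=C10(Br), C11 CMe2) and lactone locants those of oxan-2-one (O1, C2 carbonyl, C6 the O–CH carbon); the sense of the two kinetic resolutions (steps 3 and 9) is assigned from the usual empirical models and is assumed to hold for these substrates.

Step 1
Reactants: 1 3-methylbut-2-enal
Product: 3 2-bromo-3-methylbut-2-enal, via 2,3-dibromo-3-methylbutanal 2 (not isolated)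
Conditions: Br2, CH2Cl2, −20 → 0 °C; then Et3N, 0 °C → rt
Reagents that add atoms: bromine, BrBr
Why: Bromine addition to the enal followed by E1cB loss of HBr through the acidic α-hydrogen (bromination–dehydrobromination) should give the α-bromo enal, with no stereocentre involved.

Step 2
Reactants: 3 2-bromo-3-methylbut-2-enal; 4 vinylmagnesium bromide
Product: 5 rac-4-bromo-5-methylhexa-1,4-dien-3-ol
Conditions: THF, −78 °C; sat. aq. NH4Cl
Reagents that add atoms: none
Why: Grignard 1,2-addition to the aldehyde should give the racemic bis-allylic carbinol, conjugate addition being disfavoured at the fully substituted β-carbon.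

Step 3
Reactants: 5 rac-4-bromo-5-methylhexa-1,4-dien-3-ol
Product: 6 (S)-4-bromo-5-methylhexa-1,4-dien-3-ol
Conditions: lipase PS (Burkholderia cepacia), vinyl acetate, MTBE, 30 °C, to slightly beyond half conversion
Reagents that add atoms: none
Why: Lipase-catalysed kinetic resolution (enantioselective transesterification): by the Kazlauskas rule the enzyme should acylate the (R)-alcohol, with bromoalkenyl as the large and vinyl as the medium group, leaving the (S)-alcohol that becomes C6 of the lactone.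

Step 4
Reactants: 6 (S)-4-bromo-5-methylhexa-1,4-dien-3-ol; 7 3-methylbut-3-enoic acid
Product: 8 (S)-4-bromo-5-methylhexa-1,4-dien-3-yl 3-methylbut-3-enoate
Conditions: DCC, DMAP (5 mol %), CH2Cl2, 0 °C
Reagents that add atoms: none
Why: Steglich esterification at 0 °C acylates the secondary alcohol without touching its stereocentre and should keep the β,γ-alkene of the acid out of conjugation.

Step 5
Reactants: 8 (S)-4-bromo-5-methylhexa-1,4-dien-3-yl 3-methylbut-3-enoate
Product: 9 (S)-6-(1-bromo-2-methylprop-1-en-1-yl)-4-methyl-3,6-dihydro-2H-pyran-2-one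
Conditions: Grubbs II (5 mol %), 1,4-benzoquinone (10 mol %), CH2Cl2 (5 mM), 40 °C
Reagents that add atoms: none
Why: Ring-closing metathesis between the vinyl group and the 1,1-disubstituted alkene should close the six-membered β,γ-unsaturated lactone (the tetrasubstituted vinyl bromide is inert), placing the C4=C5 alkene without any lactone dienolate, which would ring-open.

Step 6
Reactants: 9 (S)-6-(1-bromo-2-methylprop-1-en-1-yl)-4-methyl-3,6-dihydro-2H-pyran-2-one
Product: 10 (4S,5R,6S)-6-(1-bromo-2-methylprop-1-en-1-yl)-4,5-dihydroxy-4-methyloxan-2-one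
Conditions: OsO4 (2 mol %), NMO, acetone/H2O, 0 °C → rt
Reagents that add atoms: osmium tetroxide (catalytic oxygen carrier), O=[Os](=O)(=O)=O; N-methylmorpholine N-oxide, C[N+]1([O-])CCOCC1; water, O
Why: Upjohn syn-dihydroxylation should occur on the ring alkene from the face opposite the bulky C6 alkenyl group, setting C4 and C5 as a cis-diol trans to that group, while the electron-poor tetrasubstituted vinyl bromide stays untouched.

Step 7
Reactants: 10 (4S,5R,6S)-6-(1-bromo-2-methylprop-1-en-1-yl)-4,5-dihydroxy-4-methyloxan-2-one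
Product: 11 (4S,5R,6S)-6-(1-bromo-2-methylprop-1-en-1-yl)-5-[(tert-butyldimethylsilyl)oxy]-4-hydroxy-4-methyloxan-2-one
Conditions: TBSOTf (1.05 equiv), 2,6-lutidine, CH2Cl2, −78 °C
Reagents that add atoms: tert-butyldimethylsilyl trifluoromethanesulfonate, CC(C)(C)[Si](C)(C)OS(=O)(=O)C(F)(F)F
Why: Silyl triflate silylation at low temperature should select the secondary C5 hydroxyl over the tertiary C4 hydroxyl on steric grounds.

Step 8
Reactants: 12 methacrolein
Product: 13 rac-2-(prop-1-en-2-yl)oxirane
Conditions: Me3S+ I−, 50% aq. NaOH, n-Bu4N+ HSO4− (cat.), CH2Cl2, rt; distil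
Reagents that add atoms: trimethylsulfonium iodide, C[S+](C)C.[I-]
Why: Corey–Chaykovsky epoxidation: the sulfonium ylide adds 1,2 to the enal carbonyl and closes the vinyl oxirane, racemic at this stage.

Step 9
Reactants: 13 rac-2-(prop-1-en-2-yl)oxirane
Product: 14 (S)-3-methylbut-3-ene-1,2-diol
Conditions: (R,R)-(salen)Co(III)OAc (0.5 mol %), H2O (0.45 equiv), 0 °C → rt; unreacted epoxide removed in vacuo
Reagents that add atoms: water, O
Why: Jacobsen hydrolytic kinetic resolution: with substoichiometric water the catalyst hydrolyses one epoxide enantiomer at the terminal carbon with retention at the stereocentre, the (R,R) catalyst being expected to give the (S)-diol.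

Step 10
Reactants: 14 (S)-3-methylbut-3-ene-1,2-diol
Product: 15 (4S)-2-(4-methoxyphenyl)-4-(prop-1-en-2-yl)-1,3-dioxolane (both C2 epimers)
Conditions: 4-MeOC6H4CH(OMe)2, PPTS (cat.), CH2Cl2, rt
Reagents that add atoms: 4-methoxybenzaldehyde dimethyl acetal, COC(OC)c1ccc(OC)cc1
Why: Acid-catalysed transacetalisation should give the p-methoxybenzylidene acetal of the 1,2-diol, whose new acetal centre is removed in the next step.

Step 11
Reactants: 15 (4S)-2-(4-methoxyphenyl)-4-(prop-1-en-2-yl)-1,3-dioxolane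
Product: 16 (S)-2-[(4-methoxybenzyl)oxy]-3-methylbut-3-en-1-ol
Conditions: DIBAL-H (2.5 equiv), CH2Cl2, −78 → 0 °C; Rochelle salt
Reagents that add atoms: none
Why: Reductive acetal opening: DIBAL-H coordinates the less hindered primary oxygen and delivers hydride to the resulting oxocarbenium ion, which should leave the PMB group on the secondary oxygen and free the primary alcohol.

Step 12
Reactants: 16 (S)-2-[(4-methoxybenzyl)oxy]-3-methylbut-3-en-1-ol
Product: 17 (S)-2-[(4-methoxybenzyl)oxy]-3-methylbut-3-en-1-yl trifluoromethanesulfonate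
Conditions: Tf2O, 2,6-lutidine, CH2Cl2, −78 °C; cold pentane filtration, used at once
Reagents that add atoms: trifluoromethanesulfonic anhydride, O=S(=O)(OS(=O)(=O)C(F)(F)F)C(F)(F)F
Why: Triflation of the primary alcohol gives an electrophile reactive enough for a hindered enolate at −78 °C, where a β-alkoxy primary iodide would be sluggish and prone to elimination.

Step 13
Reactants: 11 (4S,5R,6S)-6-(1-bromo-2-methylprop-1-en-1-yl)-5-[(tert-butyldimethylsilyl)oxy]-4-hydroxy-4-methyloxan-2-one; 17 (S)-2-[(4-methoxybenzyl)oxy]-3-methylbut-3-en-1-yl trifluoromethanesulfonate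
Product: 19 (4S,5R,6S)-6-(1-bromo-2-methylprop-1-en-1-yl)-5-[(tert-butyldimethylsilyl)oxy]-4-hydroxy-3-[(2R)-2-[(4-methoxybenzyl)oxy]-3-methylbut-3-en-1-yl]-4-methyloxan-2-one (C3 epimers), via dilithio lactone alkoxide-enolate 18 (not isolated)
Conditions: LDA (2.2 equiv), THF, −78 → −40 °C; then 17, −78 °C; sat. aq. NH4Cl
Reagents that add atoms: none
Why: Fráter–Seebach-type alkylation: the β-alkoxide–enolate dianion cannot expel its β-oxygen and should C-alkylate the primary triflate, the C3 configuration being irrelevant because the next step erases it.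

Step 14
Reactants: 19 (4S,5R,6S)-6-(1-bromo-2-methylprop-1-en-1-yl)-5-[(tert-butyldimethylsilyl)oxy]-4-hydroxy-3-[(2R)-2-[(4-methoxybenzyl)oxy]-3-methylbut-3-en-1-yl]-4-methyloxan-2-one (either C3 epimer)
Product: 23 (1S,5R,6S)-3-bromo-5-[(tert-butyldimethylsilyl)oxy]-6-hydroxy-1-[(2R)-2-[(4-methoxybenzyl)oxy]-3-methylbut-3-en-1-yl]-2,2,6-trimethylcyclohex-3-ene-1-carboxylic acid, via alkylated dilithio alkoxide-enolate 20 (not isolated), via bis-silyl ketene acetal 21 (not isolated), via rearranged bis-silyl ester 22 (not isolated)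
Conditions: LDA (3 equiv), TMSCl/Et3N, THF, −78 °C → rt; PhMe, 90 °C; then K2CO3 (cat.), MeOH, 0 °C; citric acid to pH 4
Reagents that add atoms: none
Why: Two equivalents of amide base give the lithium alkoxide–lactone enolate 20, which TMSCl traps as the silyl ether and cyclic silyl ketene acetal 21; on warming, the allyl vinyl ether unit C3=C2–O1–C6–C(Br)=CMe2 undergoes a concerted [3,3] shift in which the C3–CMe2 bond forms as O1–C6 breaks, and methanolysis of the silyl ester and trimethylsilyl ether of 22 releases 23. The closest known reaction type is the Ireland–Claisen rearrangement of alkenyl lactone enolates to cycloalkenecarboxylic acids, including β-oxido dianion cases. The cyclohexene is closed by the sigmatropic bond formation itself, through a bicyclo[2.2.2]-like boat transition state imposed by the lactone ring with the alkenyl arm axial; O1 and C2 leave the ring as the carboxyl group and the two alkene carbons enter it, so a six-membered lactone becomes a six-membered carbocycle. The single new stereocentre, quaternary C1, is controlled by the C6 carbinol configuration, because the CMe2 terminus is delivered suprafacially to the enolate face that carries the alkenyl group; the diol oxygens, trans to that arm, therefore finish cis to the carboxyl, and both C3 epimers converge because C3 is planar in the enolate. The step needs clean C-enolisation without β-elimination and a rearrangement that tolerates two adjacent quaternary carbons; the first is secured by holding the β-oxygen as an alkoxide and then a silyl ether, the second by the intramolecular, concerted nature of the shift, in which the bromine on the central allyl carbon is only a spectator.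

Step 15
Reactants: 23 (1S,5R,6S)-3-bromo-5-[(tert-butyldimethylsilyl)oxy]-6-hydroxy-1-[(2R)-2-[(4-methoxybenzyl)oxy]-3-methylbut-3-en-1-yl]-2,2,6-trimethylcyclohex-3-ene-1-carboxylic acid
Product: 25 (3R,5S,9R,10S)-7-bromo-9-[(tert-butyldimethylsilyl)oxy]-10-hydroxy-6,6,10-trimethyl-3-(prop-1-en-2-yl)-2-oxaspiro[4.5]dec-7-en-1-one, via free hydroxy acid 24 (not isolated)
Conditions: DDQ, CH2Cl2/pH 7 buffer, 0 °C → rt; then PPTS (cat.), 4 Å MS, CH2Cl2, rt
Reagents that add atoms: none
Why: Oxidative PMB cleavage by DDQ frees the side-chain carbinol, which should close onto the neighbouring carboxyl by acid-catalysed γ-lactonisation with retention at the carbinol carbon, the silyl ether keeping the ring hydroxyl from competing.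

Step 16
Reactants: 25 (3R,5S,9R,10S)-7-bromo-9-[(tert-butyldimethylsilyl)oxy]-10-hydroxy-6,6,10-trimethyl-3-(prop-1-en-2-yl)-2-oxaspiro[4.5]dec-7-en-1-one
Product: 26 (3R,5S,9R,10S)-7-bromo-9-[(tert-butyldimethylsilyl)oxy]-6,6,10-trimethyl-3-(prop-1-en-2-yl)-2-oxaspiro[4.5]dec-7-ene-1,10-diol (both C1 epimers)
Conditions: DIBAL-H (2.5 equiv), CH2Cl2, −78 °C; Rochelle salt
Reagents that add atoms: none
Why: DIBAL-H reduction of a γ-lactone at −78 °C should stop at the lactol because the tetrahedral aluminate is stable, the first equivalent being consumed by the tertiary hydroxyl.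

Step 17
Reactants: 26 (3R,5S,9R,10S)-7-bromo-9-[(tert-butyldimethylsilyl)oxy]-6,6,10-trimethyl-3-(prop-1-en-2-yl)-2-oxaspiro[4.5]dec-7-ene-1,10-diol
Product: 27 (1S,3R,5S,7S,8R)-10-bromo-8-[(tert-butyldimethylsilyl)oxy]-7,11,11-trimethyl-3-(prop-1-en-2-yl)-4,6-dioxatricyclo[5.4.0.0^1,5]undec-9-ene
Conditions: PPh3, DIAD, THF, 0 °C → rt
Reagents that add atoms: none
Why: Mitsunobu-type dehydrative acetalisation, a known mode of closing β-hydroxy lactols to strained oxetane acetals: the acidic lactol hydroxyl is activated by the phosphine–azodicarboxylate pair and the cis tertiary hydroxyl should capture the anomeric carbon under non-acidic, irreversible conditions, the C5 configuration being fixed by the obligatory cis fusion of the four- and five-membered rings.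

Step 18
Reactants: 27 (1S,3R,5S,7S,8R)-10-bromo-8-[(tert-butyldimethylsilyl)oxy]-7,11,11-trimethyl-3-(prop-1-en-2-yl)-4,6-dioxatricyclo[5.4.0.0^1,5]undec-9-ene
Product: 28 (1S,3R,5S,7S,8R)-10-bromo-7,11,11-trimethyl-3-(prop-1-en-2-yl)-4,6-dioxatricyclo[5.4.0.0^1,5]undec-9-en-8-ol
Conditions: TBAF, THF, rt → 40 °C
Reagents that add atoms: none
Why: Fluoride desilylation should liberate the allylic alcohol under basic conditions that the acetal tolerates.

Step 19
Reactants: 28 (1S,3R,5S,7S,8R)-10-bromo-7,11,11-trimethyl-3-(prop-1-en-2-yl)-4,6-dioxatricyclo[5.4.0.0^1,5]undec-9-en-8-ol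
Product: 29 (1S,3R,5S,7S,8S)-8,10-dibromo-7,11,11-trimethyl-3-(prop-1-en-2-yl)-4,6-dioxatricyclo[5.4.0.0^1,5]undec-9-ene
Conditions: CBr4, PPh3, 2,6-lutidine, CH2Cl2, 0 °C → rt
Reagents that add atoms: carbon tetrabromide, BrC(Br)(Br)Br
Why: Appel bromination: bromide should displace the alkoxyphosphonium group by SN2 with inversion, turning the (8R)-alcohol into the (8S)-bromide, while SN2′ attack is disfavoured because the far allylic terminus is the bromine-bearing carbon next to the quaternary centre.

Compound list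

1 | 3-methylbut-2-enal | CC(C)=CC=O | starting material
2 | 2,3-dibromo-3-methylbutanal (racemic) | CC(C)(Br)C(Br)C=O | intermediate
3 | 2-bromo-3-methylbut-2-enal | CC(C)=C(Br)C=O | intermediate
4 | vinylmagnesium bromide | C=C[Mg]Br | starting material
5 | rac-4-bromo-5-methylhexa-1,4-dien-3-ol | C=CC(O)C(Br)=C(C)C | intermediate
6 | (S)-4-bromo-5-methylhexa-1,4-dien-3-ol | C=C[C@H](O)C(Br)=C(C)C | intermediate
7 | 3-methylbut-3-enoic acid | C=C(C)CC(=O)O | starting material
8 | (S)-4-bromo-5-methylhexa-1,4-dien-3-yl 3-methylbut-3-enoate | C=C(C)CC(=O)O[C@@H](C=C)C(Br)=C(C)C | intermediate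
9 | (S)-6-(1-bromo-2-methylprop-1-en-1-yl)-4-methyl-3,6-dihydro-2H-pyran-2-one | O=C1CC(C)=C[C@@H](C(Br)=C(C)C)O1 | intermediate
10 | (4S,5R,6S)-6-(1-bromo-2-methylprop-1-en-1-yl)-4,5-dihydroxy-4-methyloxan-2-one | O=C1O[C@H](C(Br)=C(C)C)[C@@H](O)[C@@](C)(O)C1 | intermediate
11 | (4S,5R,6S)-6-(1-bromo-2-methylprop-1-en-1-yl)-5-[(tert-butyldimethylsilyl)oxy]-4-hydroxy-4-methyloxan-2-one | O=C1O[C@H](C(Br)=C(C)C)[C@@H](O[Si](C)(C)C(C)(C)C)[C@@](C)(O)C1 | intermediate
12 | methacrolein (2-methylprop-2-enal) | C=C(C)C=O | starting material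
13 | rac-2-(prop-1-en-2-yl)oxirane | C=C(C)C1CO1 | intermediate
14 | (S)-3-methylbut-3-ene-1,2-diol | OC[C@@H](O)C(C)=C | intermediate
15 | (4S)-2-(4-methoxyphenyl)-4-(prop-1-en-2-yl)-1,3-dioxolane (both C2 epimers) | COc1ccc(cc1)C1OC[C@@H](O1)C(C)=C | intermediate
16 | (S)-2-[(4-methoxybenzyl)oxy]-3-methylbut-3-en-1-ol | OC[C@@H](OCc1ccc(OC)cc1)C(C)=C | intermediate
17 | (S)-2-[(4-methoxybenzyl)oxy]-3-methylbut-3-en-1-yl trifluoromethanesulfonate | O=S(=O)(OC[C@@H](OCc1ccc(OC)cc1)C(C)=C)C(F)(F)F | intermediate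
18 | dilithium alkoxide–enolate of 11 (lithium enolate across C2–C3, lithium alkoxide at C4; 4S,5R,6S) | [Li]OC1=C[C@](C)(O[Li])[C@H](O[Si](C)(C)C(C)(C)C)[C@@H](C(Br)=C(C)C)O1 | intermediate
19 | (4S,5R,6S)-6-(1-bromo-2-methylprop-1-en-1-yl)-5-[(tert-butyldimethylsilyl)oxy]-4-hydroxy-3-[(2R)-2-[(4-methoxybenzyl)oxy]-3-methylbut-3-en-1-yl]-4-methyloxan-2-one (C3 epimers; Claisen precursor) | O=C1O[C@H](C(Br)=C(C)C)[C@@H](O[Si](C)(C)C(C)(C)C)[C@@](C)(O)C1C[C@@H](OCc2ccc(OC)cc2)C(C)=C | intermediate
20 | dilithium alkoxide–enolate of 19 (lithium enolate across C2–C3, lithium alkoxide at C4) | [Li]OC1=C(C[C@@H](OCc2ccc(OC)cc2)C(C)=C)[C@](C)(O[Li])[C@H](O[Si](C)(C)C(C)(C)C)[C@@H](C(Br)=C(C)C)O1 | intermediate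
21 | (4S,5R,6S)-6-(1-bromo-2-methylprop-1-en-1-yl)-5-[(tert-butyldimethylsilyl)oxy]-3-[(2R)-2-[(4-methoxybenzyl)oxy]-3-methylbut-3-en-1-yl]-4-methyl-2,4-bis[(trimethylsilyl)oxy]-5,6-dihydro-4H-pyran (cyclic silyl ketene acetal) | C[Si](C)(C)OC1=C(C[C@@H](OCc2ccc(OC)cc2)C(C)=C)[C@](C)(O[Si](C)(C)C)[C@H](O[Si](C)(C)C(C)(C)C)[C@@H](C(Br)=C(C)C)O1 | intermediate
22 | trimethylsilyl (1S,5R,6S)-3-bromo-5-[(tert-butyldimethylsilyl)oxy]-1-[(2R)-2-[(4-methoxybenzyl)oxy]-3-methylbut-3-en-1-yl]-2,2,6-trimethyl-6-[(trimethylsilyl)oxy]cyclohex-3-ene-1-carboxylate | C=C(C)[C@H](OCc1ccc(OC)cc1)C[C@@]2(C(=O)O[Si](C)(C)C)[C@](C)(O[Si](C)(C)C)[C@H](O[Si](C)(C)C(C)(C)C)C=C(Br)C2(C)C | intermediate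
23 | (1S,5R,6S)-3-bromo-5-[(tert-butyldimethylsilyl)oxy]-6-hydroxy-1-[(2R)-2-[(4-methoxybenzyl)oxy]-3-methylbut-3-en-1-yl]-2,2,6-trimethylcyclohex-3-ene-1-carboxylic acid (key-step product) | C=C(C)[C@H](OCc1ccc(OC)cc1)C[C@@]2(C(=O)O)[C@](C)(O)[C@H](O[Si](C)(C)C(C)(C)C)C=C(Br)C2(C)C | intermediate
24 | (1S,5R,6S)-3-bromo-5-[(tert-butyldimethylsilyl)oxy]-6-hydroxy-1-[(2R)-2-hydroxy-3-methylbut-3-en-1-yl]-2,2,6-trimethylcyclohex-3-ene-1-carboxylic acid | C=C(C)[C@H](O)C[C@@]2(C(=O)O)[C@](C)(O)[C@H](O[Si](C)(C)C(C)(C)C)C=C(Br)C2(C)C | intermediate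
25 | (3R,5S,9R,10S)-7-bromo-9-[(tert-butyldimethylsilyl)oxy]-10-hydroxy-6,6,10-trimethyl-3-(prop-1-en-2-yl)-2-oxaspiro[4.5]dec-7-en-1-one | C=C(C)[C@H]1C[C@@]2(C(=O)O1)[C@](C)(O)[C@H](O[Si](C)(C)C(C)(C)C)C=C(Br)C2(C)C | intermediate
26 | (3R,5S,9R,10S)-7-bromo-9-[(tert-butyldimethylsilyl)oxy]-6,6,10-trimethyl-3-(prop-1-en-2-yl)-2-oxaspiro[4.5]dec-7-ene-1,10-diol (both C1 epimers) | C=C(C)[C@H]1C[C@@]2(C(O)O1)[C@](C)(O)[C@H](O[Si](C)(C)C(C)(C)C)C=C(Br)C2(C)C | intermediate
27 | (1S,3R,5S,7S,8R)-10-bromo-8-[(tert-butyldimethylsilyl)oxy]-7,11,11-trimethyl-3-(prop-1-en-2-yl)-4,6-dioxatricyclo[5.4.0.0^1,5]undec-9-ene | C=C(C)[C@H]1C[C@@]23[C@@H](O1)O[C@]2(C)[C@H](O[Si](C)(C)C(C)(C)C)C=C(Br)C3(C)C | intermediate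
28 | (1S,3R,5S,7S,8R)-10-bromo-7,11,11-trimethyl-3-(prop-1-en-2-yl)-4,6-dioxatricyclo[5.4.0.0^1,5]undec-9-en-8-ol | C=C(C)[C@H]1C[C@@]23[C@@H](O1)O[C@]2(C)[C@H](O)C=C(Br)C3(C)C | intermediate
29 | (1S,3R,5S,7S,8S)-8,10-dibromo-7,11,11-trimethyl-3-(prop-1-en-2-yl)-4,6-dioxatricyclo[5.4.0.0^1,5]undec-9-ene | C=C(C)[C@H]1C[C@@]23[C@@H](O1)O[C@]2(C)[C@@H](Br)C=C(Br)C3(C)C | target

Total step count: 19. Longest linear sequence: 14 steps (steps 1–7 and 13–19, from 1 to 29); steps 8–12 are a five-step branch from methacrolein that joins at step 13.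

Steps most likely to fail

Step 14. Deprotonation of the hindered C3–H may be slow, the alkoxide stage may suffer retro-aldol opening or oxygen-to-oxygen silyl migration, and the congested boat transition state may be reached only after the ketene acetal has decomposed. The fallback is the neutral Claisen rearrangement of a cyclic enol ether, the known thermal conversion of 2-alkenyl-3,4-dihydro-2H-pyrans into cyclohex-3-enecarbaldehydes, which needs no enolate. It sets out from 19 and returns at 26. The tertiary hydroxyl of 19 would be capped with N-(trimethylsilyl)imidazole to give the 4-O-trimethylsilyl lactone F1. DIBAL-H at −78 °C would give the lactol F2, and mesylation–elimination (MsCl, Et3N, CH2Cl2, 0 °C → reflux) the 2-alkenyl-3,4-dihydro-2H-pyran F3. Heating in a base-washed sealed tube (PhMe, 170–190 °C) should rearrange this allyl vinyl ether through the same boat, with the same sense of chirality transfer, to the cyclohexenecarbaldehyde F4. DDQ would then remove the PMB group, the liberated carbinol closing on the aldehyde to the lactol trimethylsilyl ether F5, and buffered fluoride (TBAF/AcOH, 0 °C) would remove the trimethylsilyl group to give 26, so that steps 15 and 16 are bypassed.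

Step 17. The activated anomeric carbon may be intercepted by the hydrazide anion before the hindered tertiary hydroxyl closes the four-membered ring, or the strained acetal may reopen during isolation. The fallback separates activation from closure and runs the closure under strong base, as in the known base-induced cyclisation of 3-hydroxy glycosyl chlorides to 1,3-anhydro sugars. It sets out from 26 and returns at 27. The lactol hydroxyl of 26 would be exchanged for chloride with 1-chloro-N,N,2-trimethylprop-1-en-1-amine (CH2Cl2, 0 °C) to give the anomeric chloride F6, and KOt-Bu (THF, −78 → 0 °C) would then generate the tertiary alkoxide, which should displace chloride to give 27; elimination is excluded because the neighbouring carbon is quaternary.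

Step 19. Backside displacement at a secondary carbon flanked by a quaternary centre may be slow enough for ionisation to compete, with loss of configurational control, or for the phosphonium and HBr present to open the acetal. The fallback replaces the phosphonium activation by an isolable sulfonate and a soluble bromide source. It sets out from 28 and returns at 29. Chloromethanesulfonyl chloride and pyridine (CH2Cl2, 0 °C) would give the chloromethanesulfonate F7 with retention, and n-Bu4NBr in toluene at 40–60 °C should displace it by SN2 with inversion to give 29 under neutral, acid-free conditions.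

Further compounds

F1 | step 14 | (4S,5R,6S)-6-(1-bromo-2-methylprop-1-en-1-yl)-5-[(tert-butyldimethylsilyl)oxy]-3-[(2R)-2-[(4-methoxybenzyl)oxy]-3-methylbut-3-en-1-yl]-4-methyl-4-[(trimethylsilyl)oxy]oxan-2-one (C3 epimers) | O=C1O[C@H](C(Br)=C(C)C)[C@@H](O[Si](C)(C)C(C)(C)C)[C@@](C)(O[Si](C)(C)C)C1C[C@@H](OCc2ccc(OC)cc2)C(C)=C
F2 | step 14 | lactol from F1: the corresponding oxan-2-ol (C2 and C3 epimers) | OC1O[C@H](C(Br)=C(C)C)[C@@H](O[Si](C)(C)C(C)(C)C)[C@@](C)(O[Si](C)(C)C)C1C[C@@H](OCc2ccc(OC)cc2)C(C)=C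
F3 | step 14 | (2S,3R,4S)-2-(1-bromo-2-methylprop-1-en-1-yl)-3-[(tert-butyldimethylsilyl)oxy]-5-[(2R)-2-[(4-methoxybenzyl)oxy]-3-methylbut-3-en-1-yl]-4-methyl-4-[(trimethylsilyl)oxy]-3,4-dihydro-2H-pyran | C1=C(C[C@@H](OCc2ccc(OC)cc2)C(C)=C)[C@](C)(O[Si](C)(C)C)[C@H](O[Si](C)(C)C(C)(C)C)[C@@H](C(Br)=C(C)C)O1
F4 | step 14 | (1S,5R,6S)-3-bromo-5-[(tert-butyldimethylsilyl)oxy]-1-[(2R)-2-[(4-methoxybenzyl)oxy]-3-methylbut-3-en-1-yl]-2,2,6-trimethyl-6-[(trimethylsilyl)oxy]cyclohex-3-ene-1-carbaldehyde | C=C(C)[C@H](OCc1ccc(OC)cc1)C[C@@]2(C=O)[C@](C)(O[Si](C)(C)C)[C@H](O[Si](C)(C)C(C)(C)C)C=C(Br)C2(C)C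
F5 | step 14 | (3R,5S,9R,10S)-7-bromo-9-[(tert-butyldimethylsilyl)oxy]-6,6,10-trimethyl-3-(prop-1-en-2-yl)-10-[(trimethylsilyl)oxy]-2-oxaspiro[4.5]dec-7-en-1-ol (both C1 epimers) | C=C(C)[C@H]1C[C@@]2(C(O)O1)[C@](C)(O[Si](C)(C)C)[C@H](O[Si](C)(C)C(C)(C)C)C=C(Br)C2(C)C
F6 | step 17 | (3R,5S,9R,10S)-7-bromo-9-[(tert-butyldimethylsilyl)oxy]-1-chloro-6,6,10-trimethyl-3-(prop-1-en-2-yl)-2-oxaspiro[4.5]dec-7-en-10-ol (both C1 epimers) | C=C(C)[C@H]1C[C@@]2(C(Cl)O1)[C@](C)(O)[C@H](O[Si](C)(C)C(C)(C)C)C=C(Br)C2(C)C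
F7 | step 19 | (1S,3R,5S,7S,8R)-10-bromo-7,11,11-trimethyl-3-(prop-1-en-2-yl)-4,6-dioxatricyclo[5.4.0.0^1,5]undec-9-en-8-yl chloromethanesulfonate | C=C(C)[C@H]1C[C@@]23[C@@H](O1)O[C@]2(C)[C@H](OS(=O)(=O)CCl)C=C(Br)C3(C)C
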